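**Retrosynthetic overview**

1. Aspidin 14 is cut twice in one operation. The CH2–C4 bond of ring A (the cyclohexanetrione ring) is cut to butyrylfilicinate 12 and the ortho-quinone methide 13 of ring B (the aromatic ring). Ring A itself is cut at C4–C5, between the carbon that carries the benzylic CH2 and the enol carbon next to the CMe2 carbon C6 (Dieckmann transform), which leads to the open-chain triketo ester 11.
2. Enabling feature: ring A is a 2-acylcyclohexane-1,3,5-trione whose C5 is bonded to the quaternary, non-enolisable C6 and can therefore be carried as an ester carbonyl. C4 is the former CH3 of an acetyl group, the least hindered carbanion site. The bridging CH2 lies between the two phenolic OH groups of ring B, so it can be delivered as an ortho-quinone methide.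
3. Ester 11 comes from heptane-2,4-dione 9 and the half-ester chloride 10 of dimethylmalonic acid by C-acylation, which makes the C1–C2 bond of ring A.
4. Ring B is bought as 2,4,6-trihydroxytoluene 1. A formyl group introduced first directs the O-methylation, blocks the position between the two OH groups during acylation, and finally becomes the bridging CH2 (as the aminomethyl group of Mannich base 7).
5. Order of ring formation: ring B is present from the start; ring A is formed last, in step 6, in the same flask in which it is joined to ring B.

Key step: step 6

Remark: the target has no stereocentre and no stereogenic double bond, so no stereocontrol is needed. Polycarbonyl compounds 11, 12 and 14 are drawn in one tautomeric form. Ring A locants are C1 (ring C=O), C2 (butanoyl-bearing), C3 (C–OH), C4 (CH2-bearing), C5 (C–OH) and C6 (CMe2). Half ester 8 is assumed to be purchasable; otherwise it is one mono-saponification away from dimethyl 2,2-dimethylmalonate.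

**Route**

Step 1
Reactants: 1 2-methylbenzene-1,3,5-triol
Product: 3 2,4,6-trihydroxy-3-methylbenzaldehyde, via aryl iminium chloride 2 (not isolated)
Conditions: POCl3, DMF, EtOAc, 0 °C → rt; then H2O, 60 °C
Reagents that add atoms: N,N-dimethylformamide CN(C)C=O; water O
Why: Vilsmeier–Haack formylation: the two free ring positions of the symmetric triol are equivalent, the chloroiminium ion should attack only once because iminium salt 2 deactivates the ring, and aqueous hydrolysis releases the aldehyde.

Step 2
Reactants: 3 2,4,6-trihydroxy-3-methylbenzaldehyde
Product: 4 2,6-dihydroxy-4-methoxy-3-methylbenzaldehyde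
Conditions: MeI (1.05 equiv), K2CO3 (1.05 equiv), acetone, 0 °C → rt
Reagents that add atoms: iodomethane CI
Why: Williamson ether synthesis on the mono-phenoxide: the 4-OH is para to the formyl group, is the most acidic hydroxyl and the one least engaged in hydrogen bonding to the carbonyl, so one equivalent of base and MeI should methylate there, as is general for 2,4,6-trihydroxyaryl carbonyl compounds.

Step 3
Reactants: 4 2,6-dihydroxy-4-methoxy-3-methylbenzaldehyde
Product: 5 3-butanoyl-2,6-dihydroxy-4-methoxy-5-methylbenzaldehyde
Conditions: n-PrCOCl (1.2 equiv), AlCl3 (3.5 equiv), CH2Cl2/MeNO2, 0 °C → rt; then ice, 1 M HCl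
Reagents that add atoms: butanoyl chloride CCCC(Cl)=O
Why: Friedel–Crafts acylation: C5 of 4 is the only unsubstituted ring carbon and is activated by the ortho-OH, the ortho-OMe and the para-OH, so the substrate itself fixes the butanoyl group between OMe and OH, while the formyl group is held as its aluminium chelate and the low temperature should spare the methyl ether.

Step 4
Reactants: 5 3-butanoyl-2,6-dihydroxy-4-methoxy-5-methylbenzaldehyde
Product: 7 1-{3-[(dimethylamino)methyl]-2,4-dihydroxy-6-methoxy-5-methylphenyl}butan-1-one (Mannich base of ring B), via iminium zwitterion 6 (not isolated)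
Conditions: Me2NH (2 M in THF, 1.5 equiv), NaBH(OAc)3 (1.5 equiv), AcOH (1 equiv), ClCH2CH2Cl, rt
Reagents that add atoms: dimethylamine CNC
Why: Reductive amination: dimethylamine condenses with the aldehyde to the ortho-hydroxy iminium species 6, which NaBH(OAc)3 should reduce much faster than the hydrogen-bonded, hindered aryl ketone, so the formyl carbon becomes the CH2NMe2 group of a phenolic Mannich base.

Step 5
Reactants: 8 3-methoxy-2,2-dimethyl-3-oxopropanoic acid, 9 heptane-2,4-dione
Product: 11 methyl 4-acetyl-2,2-dimethyl-3,5-dioxooctanoate, via methyl 3-chloro-2,2-dimethyl-3-oxopropanoate 10 (not isolated)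
Conditions: 8, (COCl)2 (1.2 equiv), DMF (cat.), CH2Cl2, 0 °C → rt, evaporate; then 9, MgCl2 (1.1 equiv), pyridine (2.2 equiv), CH2Cl2, 0 °C → rt; 1 M HCl work-up
Reagents that add atoms: none
Why: Acid chloride formation followed by magnesium-mediated C-acylation of a 1,3-diketone (soft enolisation with MgCl2 and pyridine): the chelated magnesium enolate of 9 should be acylated at its central carbon and the more acidic triketone product stays bound as its chelate, which suppresses O-acylation and a second acylation, while the methyl ester is untouched.

Step 6
Reactants: 11 methyl 4-acetyl-2,2-dimethyl-3,5-dioxooctanoate, 7 1-{3-[(dimethylamino)methyl]-2,4-dihydroxy-6-methoxy-5-methylphenyl}butan-1-one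
Product: 14 aspidin, via dilithium butyrylfilicinate 12 (not isolated), via ortho-quinone methide 13 (not isolated)
Conditions: 11, LiN(i-Pr)2 (3.2 equiv), THF, −78 → 0 °C; then 7 (1.0 equiv), MeOH, 60 °C; then 1 M HCl
Reagents that add atoms: none
Why: LiN(i-Pr)2 should convert 11 into its dianion (the triacylmethanide plus the kinetic enolate at the acetyl CH3), whose CH2 carbanion attacks the ester carbonyl on the CMe2 carbon and, with loss of LiOMe, closes ring A by forming the C4–C5 bond to give 12; after MeOH and 7 are added and the mixture is warmed, the phenoxide of 7 expels HNMe2 to give 13, to which C4 of 12 adds in a Michael reaction, and rearomatisation of ring B gives 14. The closest known reaction types are the Claisen-type (Dieckmann) cyclisation of 3,5-dioxo ester dianions to cyclohexane-1,3,5-triones and the C-benzylation of acylfilicinic acids by ortho-quinone methides released from phenolic Mannich bases. Ring A closes in a 6-(enolexo)-exo-trig mode, and ring B is not touched. No stereocentre is formed. The step needs regioselection between the acetyl CH3 and the butanoyl CH2: kinetic deprotonation of a β-dicarbonyl anion favours CH3 over CH2, and the neopentyl-type ester should accept only the unhindered primary carbanion, while C6 being quaternary rules out any enolisation on the ester side. Cross-coupling is secured because 7 has no free aromatic position and cannot condense with itself, and 12 has a single C–H nucleophilic site; any enol δ-lactone formed by O-attack on the ester is reopened by the methoxide that is set free.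

**Compound list**

1 | 2-methylbenzene-1,3,5-triol (2,4,6-trihydroxytoluene) | Cc1c(O)cc(O)cc1O | starting material
2 | N-[(2,4,6-trihydroxy-3-methylphenyl)methylidene]-N-methylmethanaminium chloride (aryl iminium chloride) | C[N+](C)=Cc1c(O)cc(O)c(C)c1O.[Cl-] | intermediate
3 | 2,4,6-trihydroxy-3-methylbenzaldehyde | Cc1c(O)cc(O)c(C=O)c1O | intermediate
4 | 2,6-dihydroxy-4-methoxy-3-methylbenzaldehyde | COc1cc(O)c(C=O)c(O)c1C | intermediate
5 | 3-butanoyl-2,6-dihydroxy-4-methoxy-5-methylbenzaldehyde | CCCC(=O)c1c(O)c(C=O)c(O)c(C)c1OC | intermediate
6 | N-[(3-butanoyl-2,6-dihydroxy-4-methoxy-5-methylphenyl)methylidene]-N-methylmethanaminium, inner salt with the phenol next to the butanoyl group deprotonated (iminium zwitterion) | C[N+](C)=Cc1c(O)c(C)c(OC)c(C(=O)CCC)c1[O-] | intermediate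
7 | 1-{3-[(dimethylamino)methyl]-2,4-dihydroxy-6-methoxy-5-methylphenyl}butan-1-one | CCCC(=O)c1c(O)c(CN(C)C)c(O)c(C)c1OC | intermediate
8 | 3-methoxy-2,2-dimethyl-3-oxopropanoic acid (monomethyl dimethylmalonate) | COC(=O)C(C)(C)C(O)=O | starting material
9 | heptane-2,4-dione | CCCC(=O)CC(C)=O | starting material
10 | methyl 3-chloro-2,2-dimethyl-3-oxopropanoate | COC(=O)C(C)(C)C(Cl)=O | intermediate
11 | methyl 4-acetyl-2,2-dimethyl-3,5-dioxooctanoate | CCCC(=O)C(C(C)=O)C(=O)C(C)(C)C(=O)OC | intermediate
12 | butyrylfilicinic acid (2-butanoyl-3,5-dihydroxy-6,6-dimethylcyclohexa-2,4-dien-1-one), present in the flask as its dilithium salt | CCCC(=O)C1=C(O)C=C(O)C(C)(C)C1=O | intermediate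
13 | 2-butanoyl-5-hydroxy-3-methoxy-4-methyl-6-methylidenecyclohexa-2,4-dien-1-one (ortho-quinone methide of ring B) | C=C1C(=O)C(C(=O)CCC)=C(OC)C(C)=C1O | intermediate
14 | aspidin, 2-butanoyl-4-[(3-butanoyl-2,6-dihydroxy-4-methoxy-5-methylphenyl)methyl]-3,5-dihydroxy-6,6-dimethylcyclohexa-2,4-dien-1-one | CCCC(=O)C1=C(O)C(Cc2c(O)c(C)c(OC)c(C(=O)CCC)c2O)=C(O)C(C)(C)C1=O | target

**Step count**

Total step count: 6.
Longest linear sequence: 5 steps (steps 1, 2, 3, 4 and 6, from 1 to 14); step 5 is the one-step side branch to 11.

**Steps most likely to fail**

Step 6. The dianion may also be deprotonated and cyclise through the butanoyl α-CH2, giving the wrong ring-closure regiochemistry. In the hot basic second stage, retro-Michael cleavage could scramble the methylene bridge. The fallback removes the competing enolisable site from the ring-closing substrate. It sets out from acid chloride 10 (made from 8 as in step 5). Acylation of the lithium enolate of acetone (2 equiv, LiN(i-Pr)2, THF, −78 °C) with 10 should give methyl 2,2-dimethyl-3,5-dioxohexanoate F1, whose only terminal enolisable carbon is the acetyl methyl. NaOMe in refluxing MeOH should close F1, by the same ring bond and the same Dieckmann mode, to filicinic acid F2. Friedel–Crafts C-butanoylation of F2 (n-PrCOCl, AlCl3, PhNO2, rt; its two ring CH positions are equivalent) should give butyrylfilicinic acid 12, now isolated. The fallback comes back to the route at 12, which is then coupled with 7 (NaOMe, MeOH, 60 °C) to give 14.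

Step 3. Acylation of the formyl-bearing, chelated ring may be slow, and under the Lewis acid the formyl group may be lost by ipso substitution or the methyl ether next to the new ketone may be cleaved. The fallback builds ring B in another order, with protecting groups in place of the formyl group as the control element. It sets out from 1 and comes back at 7. Friedel–Crafts butanoylation of 1 (n-PrCOCl, AlCl3) should give 1-(2,4,6-trihydroxy-3-methylphenyl)butan-1-one F3. Benzylation with BnBr (2.1 equiv) and K2CO3 in acetone should take the para-OH and the unhindered ortho-OH and leave the chelated, methyl-flanked OH, giving 1-[4,6-bis(benzyloxy)-2-hydroxy-3-methylphenyl]butan-1-one F4. Methylation of the remaining OH (MeI, K2CO3, DMF, 60 °C) should give 1-[4,6-bis(benzyloxy)-2-methoxy-3-methylphenyl]butan-1-one F5. Hydrogenolysis (H2, Pd/C, EtOAc) should give 1-(4,6-dihydroxy-2-methoxy-3-methylphenyl)butan-1-one F6. A Mannich reaction at its single free ring position (aqueous CH2O, Me2NH, EtOH) should then give 7.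

Step 4. The strongly hydrogen-bonded aldehyde may condense incompletely with the amine. The product may also lose dimethylamine under the reaction conditions, and the resulting quinone methide would be reduced further to a C-methyl group. The fallback dispenses with the amine and the quinone methide precursor. It sets out from aldehyde 5, together with 12 isolated by acidic work-up of the first stage of step 6, and comes back at 14. A three-component reductive alkylation (L-proline cat., diethyl 2,6-dimethyl-1,4-dihydropyridine-3,5-dicarboxylate, CH2Cl2, rt) is used. Knoevenagel condensation of 12 with 5 should give 2-butanoyl-6-[(3-butanoyl-2,6-dihydroxy-4-methoxy-5-methylphenyl)methylidene]-3-hydroxy-4,4-dimethylcyclohex-2-ene-1,5-dione F7, which the dihydropyridine should reduce in the same flask by hydride transfer to 14.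

Further compounds
F1 | step 6 | methyl 2,2-dimethyl-3,5-dioxohexanoate | COC(=O)C(C)(C)C(=O)CC(C)=O
F2 | step 6 | filicinic acid (3,5-dihydroxy-4,4-dimethylcyclohexa-2,5-dien-1-one) | CC1(C)C(O)=CC(=O)C=C1O
F3 | step 3 | 1-(2,4,6-trihydroxy-3-methylphenyl)butan-1-one | CCCC(=O)c1c(O)cc(O)c(C)c1O
F4 | step 3 | 1-[4,6-bis(benzyloxy)-2-hydroxy-3-methylphenyl]butan-1-one | CCCC(=O)c1c(O)c(C)c(OCc2ccccc2)cc1OCc1ccccc1
F5 | step 3 | 1-[4,6-bis(benzyloxy)-2-methoxy-3-methylphenyl]butan-1-one | CCCC(=O)c1c(OC)c(C)c(OCc2ccccc2)cc1OCc1ccccc1
F6 | step 3 | 1-(4,6-dihydroxy-2-methoxy-3-methylphenyl)butan-1-one | CCCC(=O)c1c(OC)c(C)c(O)cc1O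
F7 | step 4 | 2-butanoyl-6-[(3-butanoyl-2,6-dihydroxy-4-methoxy-5-methylphenyl)methylidene]-3-hydroxy-4,4-dimethylcyclohex-2-ene-1,5-dione | CCCC(=O)C1=C(O)C(C)(C)C(=O)C(=Cc2c(O)c(C)c(OC)c(C(=O)CCC)c2O)C1=O
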